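The plan cuts the bond between N1, the secondary amine nitrogen of the 13-membered triaza lactam ring, and C2. C2 is the stereogenic ring carbon that also holds the lactam methylene C3 and the first carbon of the dienol chain. Tracing the ring-side Z double bond back to a triple bond makes C2 propargylic. The precursor is therefore a racemic open-chain propargylic acetate whose N-acetylated polyamine arm ends in a primary amine, stored as its ammonium salt. On a chiral copper catalyst it should ionise to an allenylidene. Amine attack then forms N1–C2, closes the ring and fixes the R centre in one operation, leaving a terminal alkyne as handle for the side chain.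

Key step: step 9

Structure check: the target is (2R)-9-acetyl-2-[(1Z,3E,5R)-5-hydroxyhepta-1,3-dien-1-yl]-1,5,9-triazacyclotridecan-4-one. The ring runs N1, C2, C3, C4(=O), N5, C6–C8, N9(Ac), C10–C13. C2 stays R from ethynyl through enynyl to dienyl, because each of these groups ranks below N1 and above C3. C5' is R and comes unchanged from the purchased alkynol.

Design notes:
- **Polyamine arm.** It is built from mono-Boc-putrescine by cyanoethylation, so the three nitrogens differ from the outset and no selective protection of spermidine is needed.
- **Storage of the seco amine.** It is kept as its trifluoroacetate and freed only in the catalyst flask, since a free primary amine and an acetate ester should not be stored in one molecule.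
- **Leaving group.** Acetate is kept, because more activated esters would be attacked by the amine.
- **Solvent.** A hindered alcohol co-solvent replaces methanol, which could capture the allenylidene at millimolar substrate concentration.

The sense of induction of 2,6-bis(cis-4,5-diphenyl-4,5-dihydrooxazol-2-yl)pyridine (diPh-pybox) on this aliphatic substrate cannot be predicted with certainty. The two ligand enantiomers are equally available, and the one that gives R at C2 is chosen by a configurational check of the ethynyl macrocycle (MTPA amide).

Step 1
Reactants: 1 tert-butyl (4-aminobutyl)carbamate (mono-Boc-putrescine); 2 acrylonitrile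
Product: 3 tert-butyl {4-[(2-cyanoethyl)amino]butyl}carbamate
Conditions: 2 (1.05 equiv), MeOH, 0 °C → rt
Reagents that add atoms: none
Why: Aza-Michael addition (cyanoethylation) of the only free amine to acrylonitrile should stop at the mono-adduct with about one equivalent of acceptor, since the secondary amine formed reacts more slowly, and it puts the future three-carbon arm on the correct nitrogen.

Step 2
Reactants: 3 tert-butyl {4-[(2-cyanoethyl)amino]butyl}carbamate
Product: 4 tert-butyl {4-[acetyl(2-cyanoethyl)amino]butyl}carbamate
Conditions: Ac2O, Et3N, CH2Cl2, 0 °C → rt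
Reagents that add atoms: acetic anhydride, CC(=O)OC(C)=O
Why: N-Acetylation of the only nucleophilic nitrogen (the carbamate NH is inert to Ac2O/Et3N) installs the acetyl group of the target at the central nitrogen before any other amine is unmasked and also blocks retro-Michael loss of acrylonitrile.

Step 3
Reactants: 4 tert-butyl {4-[acetyl(2-cyanoethyl)amino]butyl}carbamate
Product: 5 tert-butyl {4-[acetyl(3-aminopropyl)amino]butyl}carbamate
Conditions: H2 (4 bar), Raney Ni, NH3/MeOH, rt
Reagents that add atoms: none
Why: Catalytic hydrogenation of a nitrile to the primary amine over Raney Ni is standard for cyanoethylated polyamines, with ammonia suppressing secondary-amine formation and the Boc and acetamide groups being inert.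

Step 4
Reactants: 6 ethyl acetate; 7 3-(trimethylsilyl)propynal
Product: 9 rac-ethyl 3-hydroxy-5-(trimethylsilyl)pent-4-ynoate, via lithium enolate 8 (not isolated)
Conditions: 6, LiN(iPr)2, THF, −78 °C; then 7, −78 °C; aq NH4Cl
Reagents that add atoms: none
Why: Acetate aldol addition of a preformed lithium ester enolate to a non-enolisable ynal proceeds by 1,2-attack at low temperature, and the new carbinol centre is left racemic on purpose because step 9 erases it.

Step 5
Reactants: 9 rac-ethyl 3-hydroxy-5-(trimethylsilyl)pent-4-ynoate
Product: 10 rac-3-hydroxypent-4-ynoic acid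
Conditions: LiOH (3 equiv), THF/MeOH/H2O, 0 °C → rt; aq HCl to pH 2, NaCl saturation, EtOAc extraction
Reagents that add atoms: lithium hydroxide, [Li+].[OH-]
Why: Saponification of the ethyl ester and hydroxide-induced protodesilylation of the alkynylsilane take place in the same pot, which frees the terminal alkyne that the copper chemistry requires without an extra step, while the low temperature guards against retro-aldol cleavage.

Step 6
Reactants: 10 rac-3-hydroxypent-4-ynoic acid; 5 tert-butyl {4-[acetyl(3-aminopropyl)amino]butyl}carbamate
Product: 12 rac-tert-butyl [4-(acetyl{3-[(3-hydroxypent-4-ynoyl)amino]propyl}amino)butyl]carbamate, via benzotriazolyl ester 11 (not isolated)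
Conditions: N,N'-diisopropylcarbodiimide, HOBt, CH2Cl2/DMF, 0 °C → rt
Reagents that add atoms: none
Why: Carbodiimide/HOBt amide coupling acylates the primary amine far faster than the secondary propargylic alcohol, so the β-hydroxy acid can be used unprotected and is never activated as a β-acyloxy acid that could eliminate.

Step 7
Reactants: 12 rac-tert-butyl [4-(acetyl{3-[(3-hydroxypent-4-ynoyl)amino]propyl}amino)butyl]carbamate
Product: 13 rac-tert-butyl [4-(acetyl{3-[(3-acetoxypent-4-ynoyl)amino]propyl}amino)butyl]carbamate
Conditions: Ac2O (1.5 equiv), pyridine, DMAP (5 mol %), CH2Cl2, 0 °C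
Reagents that add atoms: acetic anhydride, CC(=O)OC(C)=O
Why: DMAP-catalysed O-acetylation of the secondary propargylic alcohol leaves the amide and carbamate NH groups untouched, and the weakly acidic amide α-hydrogens make β-elimination of acetate unlikely under these mild basic conditions.

Step 8
Reactants: 13 rac-tert-butyl [4-(acetyl{3-[(3-acetoxypent-4-ynoyl)amino]propyl}amino)butyl]carbamate
Product: 14 rac-4-(acetyl{3-[(3-acetoxypent-4-ynoyl)amino]propyl}amino)butan-1-aminium trifluoroacetate
Conditions: TFA/CH2Cl2 1:4, 0 °C → rt; toluene azeotrope
Reagents that add atoms: trifluoroacetic acid, OC(=O)C(F)(F)F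
Why: Acidolytic Boc cleavage gives the amine directly as its trifluoroacetate, a form in which nitrogen cannot attack the acetate, and a non-benzylic secondary propargylic acetate with a terminal alkyne should not ionise in TFA.

Step 9
Reactants: 14 rac-4-(acetyl{3-[(3-acetoxypent-4-ynoyl)amino]propyl}amino)butan-1-aminium trifluoroacetate
Product: 17 (2R)-9-acetyl-2-ethynyl-1,5,9-triazacyclotridecan-4-one, via free amine 15 (not isolated), via copper allenylidene 16 (not isolated)
Conditions: 14 added by syringe pump (12 h) to Cu(MeCN)4PF6 (20 mol %), cis-diPh-pybox (24 mol %, enantiomer giving the R macrocycle), iPr2NEt (4 equiv), CH2Cl2/tBuOH 4:1, 0 °C, Ar, final 2 mM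
Reagents that add atoms: none
Why: Proposed new method: iPr2NEt frees amine 15 from its salt and helps the pybox-bound monovalent copper to metalate the terminal alkyne, after which loss of acetate gives the planar cationic copper allenylidene 16, so both enantiomers of the acetate merge into one intermediate; the chain-end NH2 then adds to the γ-carbon, and protonation of the resulting copper acetylide releases 17 and the catalyst. The closest known reaction type is the copper-catalysed enantioselective propargylic amination of racemic propargylic esters, which is established between two molecules and for five- and six-membered rings but not for a macrocycle. Ring closure is a head-to-tail, formally 13-exo-trig process in which N1 attacks C2 while the C=C=Cu unit stays outside the ring, and slow addition keeps the stationary concentration of free amine low enough for cyclisation to outrun chain growth. The R configuration at C2 is set only by the face of the γ-carbon that the chiral ligand leaves open, since the substrate has no other stereocentre. The step needs N-attack to beat proton loss from the adjacent C3 methylene, O-to-N acetyl transfer and capture by solvent. The substrate secures this through a single basic nitrogen (the other two are amides), an acetate that is a poor acyl donor yet a sufficient leaving group, and amide rather than ester α-hydrogens, while tBuOH is too hindered to compete where methanol at this dilution could.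

Step 10
Reactants: 18 (R)-pent-1-yn-3-ol
Product: 20 (1E,3R)-1-iodopent-1-en-3-ol, via alkenylzirconocene 19 (not isolated)
Conditions: Cp2ZrHCl (2.3 equiv), THF, 0 °C → rt, dark; then I2 (1.2 equiv), −78 → 0 °C; aqueous work-up
Reagents that add atoms: iodine, [I][I]
Why: Hydrozirconation–iodinolysis: the first equivalent of Cp2ZrHCl is spent on the hydroxyl group as a zirconium alkoxide, the second adds syn with zirconium at the terminal carbon, and iodine replaces zirconium with retention to give the E-iodoalkene without touching the R carbinol centre bought in with 18.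

Step 11
Reactants: 17 (2R)-9-acetyl-2-ethynyl-1,5,9-triazacyclotridecan-4-one; 20 (1E,3R)-1-iodopent-1-en-3-ol
Product: 21 (2R)-9-acetyl-2-[(3E,5R)-5-hydroxyhept-3-en-1-yn-1-yl]-1,5,9-triazacyclotridecan-4-one
Conditions: Pd(PPh3)4 (5 mol %), CuI (10 mol %), Et3N (3 equiv), degassed THF/DMF, rt
Reagents that add atoms: none
Why: Sonogashira coupling of a terminal alkyne with an E-iodoalkene proceeds at room temperature with retention of alkene geometry and tolerates free hydroxyl, secondary amine and amide groups, and because 20 is a single enantiomer any minor enantiomer carried over from step 9 becomes a diastereomer that can be removed here.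

Step 12
Reactants: 21 (2R)-9-acetyl-2-[(3E,5R)-5-hydroxyhept-3-en-1-yn-1-yl]-1,5,9-triazacyclotridecan-4-one
Product: 22 (2R)-9-acetyl-2-[(1Z,3E,5R)-5-hydroxyhepta-1,3-dien-1-yl]-1,5,9-triazacyclotridecan-4-one (target)
Conditions: Zn(Cu/Ag), MeOH/H2O 1:1, rt → 40 °C, dark; filtration through Celite
Reagents that add atoms: none
Why: Boland reduction with zinc activated by copper and silver delivers two hydrogens syn to a conjugated alkyne and spares alkenes, so the enyne should give the 1Z,3E-diene without protection of the amine or alcohol and without touching either stereocentre.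

Compound list
1 | tert-butyl (4-aminobutyl)carbamate | CC(C)(C)OC(=O)NCCCCN | starting material
2 | acrylonitrile | C=CC#N | starting material
3 | tert-butyl {4-[(2-cyanoethyl)amino]butyl}carbamate | CC(C)(C)OC(=O)NCCCCNCCC#N | intermediate
4 | tert-butyl {4-[acetyl(2-cyanoethyl)amino]butyl}carbamate | CC(C)(C)OC(=O)NCCCCN(CCC#N)C(C)=O | intermediate
5 | tert-butyl {4-[acetyl(3-aminopropyl)amino]butyl}carbamate | CC(C)(C)OC(=O)NCCCCN(CCCN)C(C)=O | intermediate
6 | ethyl acetate | CCOC(C)=O | starting material
7 | 3-(trimethylsilyl)propynal | C[Si](C)(C)C#CC=O | starting material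
8 | lithium enolate of ethyl acetate (not isolated) | [Li]OC(=C)OCC | intermediate
9 | rac-ethyl 3-hydroxy-5-(trimethylsilyl)pent-4-ynoate | CCOC(=O)CC(O)C#C[Si](C)(C)C | intermediate
10 | rac-3-hydroxypent-4-ynoic acid | OC(=O)CC(O)C#C | intermediate
11 | rac-benzotriazol-1-yl 3-hydroxypent-4-ynoate (not isolated) | C#CC(O)CC(=O)On1nnc2ccccc12 | intermediate
12 | rac-tert-butyl [4-(acetyl{3-[(3-hydroxypent-4-ynoyl)amino]propyl}amino)butyl]carbamate | C#CC(O)CC(=O)NCCCN(C(C)=O)CCCCNC(=O)OC(C)(C)C | intermediate
13 | rac-tert-butyl [4-(acetyl{3-[(3-acetoxypent-4-ynoyl)amino]propyl}amino)butyl]carbamate | CC(=O)OC(C#C)CC(=O)NCCCN(C(C)=O)CCCCNC(=O)OC(C)(C)C | intermediate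
14 | rac-4-(acetyl{3-[(3-acetoxypent-4-ynoyl)amino]propyl}amino)butan-1-aminium trifluoroacetate | CC(=O)OC(C#C)CC(=O)NCCCN(C(C)=O)CCCC[NH3+].[O-]C(=O)C(F)(F)F | intermediate
15 | rac-N-{3-[acetyl(4-aminobutyl)amino]propyl}-3-acetoxypent-4-ynamide, the free seco amine (not isolated) | CC(=O)OC(C#C)CC(=O)NCCCN(C(C)=O)CCCCN | intermediate
16 | cationic copper allenylidene of the seco amine, pybox ligand omitted (not isolated) | [Cu+]=C=C=CCC(=O)NCCCN(C(C)=O)CCCCN | intermediate
17 | (2R)-9-acetyl-2-ethynyl-1,5,9-triazacyclotridecan-4-one | C#C[C@H]1CC(=O)NCCCN(C(C)=O)CCCCN1 | intermediate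
18 | (R)-pent-1-yn-3-ol | CC[C@@H](O)C#C | starting material
19 | (1E,3R)-O,C1-bis(chlorozirconocenyl) adduct of pent-1-en-3-ol, Cp rings drawn σ-bonded (not isolated) | CC[C@@H](O[Zr](Cl)(C1C=CC=C1)C1C=CC=C1)/C=C/[Zr](Cl)(C1C=CC=C1)C1C=CC=C1 | intermediate
20 | (1E,3R)-1-iodopent-1-en-3-ol | CC[C@@H](O)/C=C/I | intermediate
21 | (2R)-9-acetyl-2-[(3E,5R)-5-hydroxyhept-3-en-1-yn-1-yl]-1,5,9-triazacyclotridecan-4-one | CC[C@@H](O)/C=C/C#C[C@H]1CC(=O)NCCCN(C(C)=O)CCCCN1 | intermediate
22 | (2R)-9-acetyl-2-[(1Z,3E,5R)-5-hydroxyhepta-1,3-dien-1-yl]-1,5,9-triazacyclotridecan-4-one | CC[C@@H](O)/C=C/C=C\[C@H]1CC(=O)NCCCN(C(C)=O)CCCCN1 | target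

Total step count: 12.
Longest linear sequence: 9 steps (1, 2, 3, 6, 7, 8, 9, 11, 12), starting from 1.

Steps most likely to fail

**1. Step 9.**
- What may go wrong: proton loss from C3 of the allenylidene, possibly followed by non-selective conjugate re-addition of the amine. Other failure modes are chain growth between molecules, displacement of the chiral ligand from copper by the polyamine with loss of facial selectivity, and sluggish ionisation of an aliphatic acetate.
- Fallback: known chemistry with auxiliary control and a different ring-closing bond, setting out from 7 and returning at 17.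
- β-Amino acid part: condensation of 7 with (S)-tert-butanesulfinamide (Ti(OEt)4, THF) should give the N-sulfinyl imine F1. Enolate 8, made from 6 as in step 4, is transmetalated with ClTi(OiPr)3 to the triisopropoxytitanium enolate F2. F2 adds to F1 at −78 °C through a closed chair transition state to give the (3R)-β-sulfinamido ester F3. The mirror-image auxiliary is equally available should the sense of addition require it. LiOH then removes the ester and silyl groups to give the sulfinamido acid F4.
- Polyamine part: in parallel, 4,4-diethoxybutan-1-amine is taken through the operations of steps 1–3 (2; Ac2O; H2, Raney Ni, NH3). This leads via the cyanoethyl amine F5 and the N-acetyl nitrile F6 to the amino acetal F7.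
- Ring closure: carbodiimide coupling of F4 with F7 gives the seco amide F8. Aqueous HCl in THF cleaves the sulfinyl group and the acetal to the amino aldehyde F9, which is kept protonated. F9 is added slowly to NaBH(OAc)3 and iPr2NEt in dilute 1,2-dichloroethane. Intramolecular reductive amination through the cyclic imine F10 then closes the ring at N1–C13, leaves the already fixed C2 untouched and gives 17.

**2. Step 12.**
- What may go wrong: over-reduction of the diene, stalling through adsorption of the basic, polar substrate on the metal surface, or Z-to-E isomerisation on prolonged warming.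
- Fallback: it sets out from 17 and returns at 22, bypassing 21.
- Rhodium-catalysed trans-hydroboration of the terminal alkyne of 17 uses pinacolborane, [Rh(cod)Cl]2, P(iPr)3 and Et3N in THF at rt. It runs through a rhodium vinylidene and places boron cis to C2, which should give the Z-alkenylboronate F11.
- Suzuki–Miyaura coupling of F11 with 20 (Pd(PPh3)4, aq K3PO4, THF, rt) joins the two sp2 carbons with retention at both alkenes. The Z geometry then no longer depends on a reduction.

**3. Step 10.**
- What may go wrong: consumption of hydride by the hydroxyl group with incomplete hydrometalation, erosion of regiocontrol, or loss of light-sensitive material during iodinolysis.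
- Fallback: it sets out from 18 and returns at 20.
- Palladium-catalysed hydrostannation (Bu3SnH, Pd2(dba)3, PCy3·HBF4, iPr2NEt, CH2Cl2, 0 °C) tolerates the free alcohol and, with the bulky phosphine, favours the terminal E isomer. It gives the E-alkenylstannane F12.
- Iododestannylation of F12 with I2 (CH2Cl2, 0 °C) proceeds with retention and gives 20.

Further compounds
F1 | step 9 | (S,E)-2-methyl-N-[3-(trimethylsilyl)prop-2-yn-1-ylidene]propane-2-sulfinamide | CC(C)(C)[S@](=O)/N=C/C#C[Si](C)(C)C
F2 | step 9 | triisopropoxytitanium enolate of ethyl acetate | C=C(OCC)O[Ti](OC(C)C)(OC(C)C)OC(C)C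
F3 | step 9 | ethyl (3R)-3-{[(S)-tert-butylsulfinyl]amino}-5-(trimethylsilyl)pent-4-ynoate | CCOC(=O)C[C@@H](N[S@@](=O)C(C)(C)C)C#C[Si](C)(C)C
F4 | step 9 | (3R)-3-{[(S)-tert-butylsulfinyl]amino}pent-4-ynoic acid | OC(=O)C[C@@H](N[S@@](=O)C(C)(C)C)C#C
F5 | step 9 | 3-[(4,4-diethoxybutyl)amino]propanenitrile | CCOC(CCCNCCC#N)OCC
F6 | step 9 | N-(2-cyanoethyl)-N-(4,4-diethoxybutyl)acetamide | CCOC(CCCN(CCC#N)C(C)=O)OCC
F7 | step 9 | N-(3-aminopropyl)-N-(4,4-diethoxybutyl)acetamide | CCOC(CCCN(CCCN)C(C)=O)OCC
F8 | step 9 | (3R)-N-{3-[acetyl(4,4-diethoxybutyl)amino]propyl}-3-{[(S)-tert-butylsulfinyl]amino}pent-4-ynamide | CCOC(CCCN(CCCNC(=O)C[C@@H](N[S@@](=O)C(C)(C)C)C#C)C(C)=O)OCC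
F9 | step 9 | (3R)-N-{3-[acetyl(4-oxobutyl)amino]propyl}-3-aminopent-4-ynamide | C#C[C@H](N)CC(=O)NCCCN(C(C)=O)CCCC=O
F10 | step 9 | (2R)-9-acetyl-2-ethynyl-1,5,9-triazacyclotridec-1(13)-en-4-one (cyclic imine) | C#C[C@H]1CC(=O)NCCCN(C(C)=O)CCCC=N1
F11 | step 12 | (2R)-9-acetyl-2-[(Z)-2-(4,4,5,5-tetramethyl-1,3,2-dioxaborolan-2-yl)ethenyl]-1,5,9-triazacyclotridecan-4-one | CC1(C)OB(/C=C\[C@H]2CC(=O)NCCCN(C(C)=O)CCCCN2)OC1(C)C
F12 | step 10 | (1E,3R)-1-(tributylstannyl)pent-1-en-3-ol | CC[C@@H](O)/C=C/[Sn](CCCC)(CCCC)CCCC
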